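In a one-step world each electrophile takes one nucleophile and gives one target, and the curve ends where the smaller charge has been used. I test that picture on the epsilon table, where electrophile is in excess.

| flask | electrophile | nucleophile | gas | remark | time |
|---|---|---|---|---|---|
| delta | 0.54 M | 0.72 M | 64 mM (held) | run made earlier |  |
| epsilon | 1.2 M | 0.72 M | 64 mM (held) | run made earlier |  |
| eta | 0.80 M | 1.1 M | 64 mM (held) | run made earlier |  |
| flask | 0.80 M | 0.720 M | 64 mM (held) |  | 2.0 min |

| run | time / s | electrophile / % | target / % |
|---|---|---|---|
| delta | 10.0 | 16.3 | 81.5 |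
| delta | 12.0 | 15.2 | 85.9 |
| delta | 20.0 | 10.3 | 90.2 |
| delta | 30.0 | 2.2 | 95.5 |
| delta | 40.0 | 1.7 | 99.9 |
| delta | 60.0 | 0.5 | 97.9 |
| delta | 80.0 | 0 | 98.7 |
| epsilon | 10.0 | 51.6 | 45.7 |
| epsilon | 12.0 | 53.4 | 48.0 |
| epsilon | 20.0 | 45.3 | 53.8 |
| epsilon | 30.0 | 41.4 | 56.6 |
| epsilon | 50.0 | 38.3 | 60.5 |
| epsilon | 80.0 | 38.1 | 60.0 |
| eta | 10.0 | 13.5 | 83.9 |
| eta | 20.0 | 7.0 | 92.5 |
| eta | 40.0 | 1.0 | 100.3 |
| eta | 80.0 | 0.5 | 100.3 |

(standard deviation of a reading: 1 percentage point)

- part of the electrophile that has reacted at 2.0 min
- share of the unused nucleophile that is free and not bound as protonated nucleophile, at 2.0 min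

- at the start none of the gas is in solution
- the earlier runs do not show how much of nucleophile is bound; that part of a forecast is a guess

The last two rows of the epsilon table barely differ, and each reading carries a scatter of 1 percentage point, so I replace them by their mean. The target column then gives 0.723 M, about the 0.72 M of nucleophile charged, so these readings fit the one-to-one picture. The electrophile column gives 0.742 M, which leaves 0.0186 M unaccounted for, a reading that carries the scatter.

In the flask nucleophile is less than electrophile, so I carry the ceiling, 90.0% here, the nucleophile charged over the electrophile charged, which is what the limiting reagent can turn into target.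

Can the flask reach it in time? The fourth row of the epsilon table gives a mean rate of 0.0226 M s⁻¹, so as a rough estimate a straight line at that rate fills the flask's ceiling in 31.8 s, shorter than 2.0 min. That line hides the slowing tail, but the epsilon table has flattened by 50.0 s, also shorter than 2.0 min. I therefore commit to c at 90.0%, or up to 2.32% of the flask's electrophile above it. The share fr I cannot read from these runs.

The forecast gives 89.5% (86.5% to 92%) and 35% (5% to 85%), saying “nucleophile is therefore limiting”.

The flask gives c = 91.4% and fr = 48.0%.

    electrophile + nucleophile → acid set free + target (k = 6.90 M⁻¹ s⁻¹)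
    nucleophile + acid set free ⇌ protonated nucleophile, settled at all times (K = 540 M⁻¹)
    acid set free + free base ⇌ salt of the base (K = 5500 M⁻¹, k = 4.20 M⁻¹ s⁻¹)
    gas ⇌ free base, rate k4*(csat - [free base]) (kL = 1.70 s⁻¹)
    electrophile + acid set free → side product (k = 0.0150 M⁻¹ s⁻¹)

At 2.00 min the flask holds 90.0% target, at its ceiling of 90.0%, and 1.35% side product, with 0% of the nucleophile left. The neighbour with 0.18 M of nucleophile has its ceiling cut from 90.0% to 22.5% and gives c = 23.4%. Left until 20.0 min, the flask still holds 90.0% target, while its electrophile falls by 0.28 points to 8.37% and its side product rises to 1.63%.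

The earlier runs and the new flask stem from a simulated flask with constants of no real substance; scatter was added.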